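The choice lies between feeding the substrate and feeding the coupling partner, and the earlier runs favour the partner.

| setting | autumn | dusk | winter | noon | Friday's | Tuesday's | Thursday's |
|---|---|---|---|---|---|---|---|
| substrate | 0.050 M | 0.034 M | 0.075 M | 0.050 M | 0.050 M | 0.050 M (fed, over 20 min) | 0.050 M |
| coupling partner | 0.10 M | 0.10 M | 0.10 M | 0.15 M | 0.100 M | 0.100 M | 0.100 M (fed, over 20 min) |
| free catalyst | 35 µM | 35 µM | 35 µM | 35 µM | 35 µM | 35 µM | 35 µM |
| remark | run made earlier | run made earlier | run made earlier | run made earlier | everything together at the start | all else is in the flask from the start; the feed brings no volume worth counting | all else is in the flask from the start; the feed brings no volume worth counting |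
| time |  |  |  |  | 1.5 h | 1.5 h | 1.5 h |

| run | time / min | side product / % | target / % |
|---|---|---|---|
| autumn | 6.00 | 2 | 6 |
| autumn | 20.0 | 11 | 3 |
| autumn | 40.0 | 22 | 3 |
| autumn | 50.0 | 22 | 2 |
| dusk | 8.00 | 3 | 5 |
| dusk | 15.0 | 10 | 8 |
| dusk | 40.0 | 23 | 1 |
| dusk | 90.0 | 34 | 4 |
| winter | 25.0 | 10 | 2 |
| winter | 50.0 | 14 | 0 |
| winter | 60.0 | 17 | 1 |
| winter | 90.0 | 17 | 0 |
| noon | 12.0 | 5 | 5 |
| noon | 30.0 | 18 | 2 |
| noon | 60.0 | 26 | 0 |
| noon | 90.0 | 24 | 0 |

(each reading ± 1.5 percentage points)

- a species is counted by the substrate in it: one side product counts as two

- the flask that comes out highest in amount of side product, in percent of the substrate charged; "all alike" if 1.5 percentage points covers them all (Friday's / Tuesday's / Thursday's / all alike)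
- amount of side product at the end, in percent of the substrate charged, Friday's
- amount of side product at the end, in percent of the substrate charged, Tuesday's
- amount of side product at the end, in percent of the substrate charged, Thursday's

Does the side product follow the substrate? Winter was charged with 2.21 times the substrate of dusk, yet at 90.0 min winter's side product holds 12.8 mM of substrate and dusk's 11.6 mM, a ratio of 1.10. So a slow substrate feed should change little, and Tuesday's should land near Friday's, which repeats autumn's recipe and should level off near autumn's 22.0%.

Does it follow the partner? That level gives 0.110; call this the return r, the side product, counted as substrate in it, won per partner added. Noon's extra partner lifted the level to 25.0%, a reading with a scatter of 1.5 percentage points, so the added portion returned only 0.0300, less than the first portion. The return therefore appears to fall as more partner is charged at once. Thursday's partner goes in over 20 min instead of at once, so that flask is spared the start at 0.100 M that Friday's has, and Thursday's should return more than 0.110 and come out highest.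

The forecast gives all alike, with 24%, 23.5% and 24% for Friday's, Tuesday's and Thursday's, holding that “the catalyst dies after a fixed number of turnovers”.

The flasks give Thursday's as highest, with 25.5%, 20.6% and 38.4% in the same order.

    catalyst intermediate D → free catalyst + target (k = 2.49 /s)
    substrate + target → side product (k = 0.0325 /M/s)
    2 coupling partner → homo dimer (k = 0.0670 /M/s)
    coupling partner + catalyst intermediate A → catalyst intermediate B (k = 8.88 /M/s)
    catalyst intermediate C ⇌ catalyst intermediate D (K = 0.711, k = 9.49 /s)
    substrate + free catalyst ⇌ catalyst intermediate A (K = 255 /M, k = 411 /M/s)
    catalyst intermediate B → by-product + catalyst intermediate C (k = 63.1 /s)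

Thursday's returned r = 0.192, above 0.110, while Tuesday's ended 4.9 points below Friday's. In Tuesday's flask the partner, the limiting reagent with 0.58% left at 1.50 h, went early: half of the homo dimer turnover was done by 1.11 min, sooner than the 0.224 h for substrate joining free catalyst. In Thursday's flask 24.1% of the partner still stood at 0.333 h, and by-product reached 0.0100 M by 1.50 h, against 0.00656 M in Friday's. Tuesday's recipe with 5.9 × 10⁻⁵ M of free catalyst returned r = 0.153.

The numbers in the tables stem from a simulated flask with constants of no real substance.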